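The numbers in the tables stem from a simulated flask with constants of no real substance, noise included.

I began at the late end of the earlier runs, where the target at 30.0 min stood at 3.8%, 4.1% and 4.4% in the teal, red and violet runs, although the red run held 4.00 times the starting material of the teal run and the violet run half its base, so I kept their mean as the draw rate, the share of the charged starting material turned into target each minute, 0.00137 /min.

| flask | starting material | coupling partner | base | remark | time |
|---|---|---|---|---|---|
| teal | 0.75 M | 1.2 M | 0.45 M | run made earlier |  |
| red | 3 M | 1.2 M | 0.45 M | run made earlier |  |
| violet | 1.5 M | 1.2 M | 0.23 M | run made earlier |  |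
| flask | 1.5 M | 1.20 M | 0.450 M |  | 40 min |

- teal (time / min: starting material / %, target / %): 2.50: 99.4, 0.5; 6.00: 98.9, 0.3; 15.0: 97.8, 2.1; 30.0: 96.1, 3.8
- red (time / min: starting material / %, target / %): 8.00: 98.6, 0.9; 15.0: 98.5, 2.0; 25.0: 96.4, 3.1; 30.0: 95.8, 4.1
- violet (time / min: starting material / %, target / %): 4.00: 99.4, 0.7; 12.0: 98.1, 1.5; 20.0: 97.9, 2.3; 30.0: 95.5, 4.4

(scatter of a reading: 0.3 percentage points)

- part of the starting material that has reacted at 40 min
- share of the unused coupling partner that is free and not bound as idle adduct, at 40 min

- the earlier runs do not show how much of coupling partner is bound; that part of a forecast is a guess

For the new flask I kept books on the coupling partner, the limiting reagent, since its charge of 1.20 M is smaller than the 1.5 M of starting material. Over 40 min the draw rate gave me 5.47% of the starting material as target. Booking one coupling partner per target, that entry came to 6.83% of the partner's charge, and the remaining 93.2% stood as unused, its division between free partner and idle adduct a guess. The forecast, which is not my reckoning, gave 5.4%, less than my figure, and 88% free, saying “so it is probably mostly free”.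

The flask gave 5.39% reacted and >99.9% free, with 93% of the coupling partner left and idle adduct at 0.0400% of the partner's charge, under this scheme:

    starting material + coupling partner + by-product → target + 2 by-product (k = 0.0916 /M²/min)
    starting material + coupling partner → target + by-product (k = 0.00110 /M/min)
    base + by-product ⇌ salt, settled at all times (K = 93.0 /M)
    coupling partner + by-product ⇌ idle adduct, settled at all times (K = 0.190 /M)

I then ran the same books on the neighbouring flask, which held 0.38 M of starting material and everything else as before. The draw rate again gave 5.47% over 40 min, but the target entry shrank to 1.73% of the partner's charge, leaving 98.3% unused. That flask gave 5.20% reacted, with 98% of its coupling partner left and >99.9% of the unused partner free.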